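# Total synthesis proposal for plakortone N: C6 methyl group added last to a bicyclic oxocarbenium ion

## Structural features

Numbering used throughout: C1 is the lactone carbonyl, C2 its CH2, C3 the ring-fusion CH, C4 the ring-fusion C(CH3), C5 the ring CH2, C6 the fully substituted ether carbon, C7–C18 the (CH2)12 chain, and O1 the tetrahydrofuran oxygen. The core is a cis-fused 2,6-dioxabicyclo[3.3.0]octan-3-one in which a γ-lactone (C1, C2, C3, C4, lactone O) and a tetrahydrofuran (O1, C3, C4, C5, C6) share the C3–C4 bond; C6 carries a methyl group and an unbranched, unfunctionalised chain that ends in a para-substituted phenol. There are three stereocentres, (3S,4S,6S): C3 and C4 are neighbours tied together by the cis fusion, C6 is insulated from C4 by C5H2 and from C3 by O1, and both C4 and C6 are tetrasubstituted C–O carbons. Fragile points are the lactone (bases, hard nucleophiles, retro-oxa-Michael at C3), the tertiary C4–O acyl bond (it can be expelled with aromatisation to a furan once C5–C6 unsaturation appears under acid), and the oxidation-sensitive phenol. The real difficulty is the 1,3-relation of C6 to C4: the two carbon substituents of C6, CH3 and CH2R, are sterically almost alike, so a finished C6 centre can neither direct the formation of C3/C4 nor be set by a process that must tell these two groups apart. C6 can be controlled from the ring only while it is trigonal, by telling apart the two faces of the tetrahydrofuran ring. The key step exploits the fact that the C6 methyl group stands on the same face of the tetrahydrofuran ring as the C4–O(lactone) bond and opposite to the C4 methyl group, which is the face on which the ring oxocarbenium ion C6=O1(+) is expected to accept a nucleophile. A second, hidden feature is that C1–C6, the C4 methyl group and the oxygen on C1 are the atoms of a para-methylanisole ring (compound 1) cut open between C1 and C6.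

## Logic of the disconnections

**17 ⇒ 16.**
- Cut: none in the skeleton; the phenolic O–H is masked as O–CH2Ph.
- Reason: the phenol would not survive the organomagnesium, dioxirane and organoaluminium steps.
- Demand: the mask must fall under neutral conditions that leave the lactone and the tertiary ethers alone.

**16 ⇒ 14 (through 15), the key disconnection.**
- Cut: the C6–CH3 bond.
- Reason: removing the methyl group, not the chain, leaves C6 as a ketal carbon inside the intact bicycle. C6 is then trigonal in 15, and its faces are differentiated by the C4 substituents.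
- Gain: the hardest stereocentre disappears, and 14 is only the cyclised form of an acyclic keto ester.
- Demand: the methyl nucleophile must arrive syn to the lactone oxygen, faster than proton loss from C5/C7, and must ignore the lactone.

**14 ⇒ 12 (through 13).**
- Cut: O1–C6, C6–OCH3 and C4–O(lactone).
- Reason and gain: both rings open at once to an acyclic epoxy keto ester that holds only the two adjacent stereocentres of a cis-epoxide.
- Demand: the epoxide must be opened at its tertiary carbon C4 with clean inversion by the ester carbonyl oxygen. The freed C3 hydroxyl then lies cis to the C5 arm and can reach the C6 ketone.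

**12 ⇒ 11 ⇒ 10.**
- Cut: the C6 carbonyl is taken back to a carbinol, and the C3–O and C4–O bonds of the epoxide are taken back to the Z-alkene.
- Reason: the alkene is epoxidised before the ketone exists because the β,γ-relationship of ketone and alkene or epoxide is base-sensitive.
- Gain: 10 has no stereocentre that matters.
- Demand: one catalyst-controlled, suprafacial oxygen transfer to a trialkyl alkene sets C3 and C4 together.

**10 ⇒ 4 + 8 (through 9).**
- Cut: C6–C7.
- Reason and gain: the whole lipophilic half is split from a six-carbon head piece at the only carbon that is later a carbonyl, so no stereochemistry is at stake.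
- Demand: chemoselective addition to an enolisable aldehyde in the presence of a methyl ester.

**4 ⇒ 2 ⇒ 1 (through 3).**
- Cut (reconnection): C1 and C6 are joined to a six-membered ring, which is then rearomatised.
- Reason and gain: the ring guarantees the Z geometry of C3=C4 that the anti-opening in the cascade requires. It also delivers C1 and C6 in different oxidation states.
- Demand: the oxidative cleavage must take only the enol ether double bond of 2.

**8 ⇒ 5 + 6 (through 7).**
- Cut: aryl–C18.
- Gain: two bulk chemicals.
- Demand: mono-substitution of a symmetrical dibromide.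

## Other disconnections considered

**Alternative 1:** (the first that comes to mind) cut O1–C3. The forward key step is an intramolecular oxa-Michael addition (5-exo-trig) of the C6 tertiary hydroxyl of hydroxy butenolide A1 to C3, with the cis fusion enforced by the ring.
- A1 already contains both tetrasubstituted carbinol carbons C4 and C6 in an acyclic 1,3-relationship, so the ring closure solves only C3, the easiest centre.
- Since CH3 and CH2R at C6 cannot be told apart by a neighbouring centre, C4 and C6 each need their own asymmetric operation, which lengthens the route.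
- Addition of a hindered tertiary alkoxide is also reversible.

**Alternative 2:** cut O1–C3, C1–C2 and C1–O(C4) together. The forward key step is a Pd(II)-mediated oxypalladation of the vinyl group of enediol A2 by the C6 hydroxyl, followed by CO insertion and capture of the acyl-palladium by the C4 hydroxyl.
- This builds both rings and brings in C1 in one operation, which is attractive for the skeleton.
- A2 holds the same acyclic C4/C6 bis-tertiary diol, so the stereochemical core of the problem is moved backwards, not solved.
- The chosen plan needs one asymmetric reaction for all three centres.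

**Alternative 3:** delete the lactone ring oxygen (cut C4–O, reconnect C4–C1). The forward key step is a Baeyer–Villiger oxygen insertion into cyclobutanone A4, itself formed by [2+2] cycloaddition of a ketene to the C3=C4 enol ether bond of dihydrofuran A3.
- Both regiochemistries are right by mechanism. The nucleophilic C4 bonds to the ketene carbonyl carbon, and the quaternary C4 migrates.
- The face of A3 is differentiated only by CH3 versus CH2R at C6, remote from both reacting carbons, so no reasoned facial preference can be claimed.
- A3 needs a separately made enantiopure quaternary centre, and an activated ketene would add a dehalogenation step.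

Key step: step 8

Assumption: the L-fructose-derived enantiomer of the Shi ketone is treated as a purchasable catalyst. Compounds 10 and 11 are carried as C6 carbinol epimers and 13 and 14 as C6 anomers, so their SMILES leave C6 undefined.

## Route

**Step 1**
Reactants: 1 4-methylanisole
Product: 2 1-methoxy-4-methylcyclohexa-1,4-diene
Conditions: Li, NH3(l), THF, t-BuOH, −78 to −33 °C; then H2O
Reagents that add atoms: none
Why: Birch reduction: protonation occurs at the unsubstituted positions ortho and meta to the methoxy group, so both donor substituents stay on the two remaining, non-conjugated double bonds; no stereocentre is formed.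

**Step 2**
Reactants: 2 1-methoxy-4-methylcyclohexa-1,4-diene
Product: 4 methyl (3Z)-4-methyl-6-oxohex-3-enoate, via methyl (3Z)-6-hydroperoxy-6-methoxy-4-methylhex-3-enoate 3 (not isolated)
Conditions: O3 (1.0 equiv), CH2Cl2–MeOH, −78 °C; then Me2S, −78 °C to rt
Reagents that add atoms: ozone, [O-][O+]=O; methanol, CO (its atoms stay only in 3)
Why: Chemoselective ozonolysis: the enol ether double bond is far more electron-rich than the trialkyl alkene and takes the single equivalent of ozone; Criegee cleavage leaves the ester at C1 and a carbonyl oxide at C6 that methanol traps as 3 and Me2S reduces. The surviving C3=C4 bond keeps the cis arrangement of C2 and C5 imposed by the ring, so 4 should be the pure Z isomer.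

**Step 3**
Reactants: 5 1-(benzyloxy)-4-bromobenzene; 6 1,12-dibromododecane
Product: 8 1-(benzyloxy)-4-(12-bromododecyl)benzene, via 4-(benzyloxy)phenylmagnesium bromide 7 (not isolated)
Conditions: 5, Mg, THF, reflux; then 6 (3 equiv), Li2CuCl4 (cat.), THF, 0 °C to rt
Reagents that add atoms: magnesium, [Mg] (its atom stays only in 7)
Why: Copper-catalysed (Kochi-type) coupling of an aryl Grignard reagent with a primary alkyl bromide; the excess of 6 suppresses double arylation and can be recovered.

**Step 4**
Reactants: 8 1-(benzyloxy)-4-(12-bromododecyl)benzene; 4 methyl (3Z)-4-methyl-6-oxohex-3-enoate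
Product: 10 methyl (3Z)-18-[4-(benzyloxy)phenyl]-6-hydroxy-4-methyloctadec-3-enoate (both C6 epimers), via 12-[4-(benzyloxy)phenyl]dodecylmagnesium bromide 9 (not isolated)
Conditions: 8, Mg, THF, 40 °C; then added to 4, THF, −78 °C; then H2O
Reagents that add atoms: magnesium, [Mg] (its atom stays only in 9)
Why: Grignard 1,2-addition: at −78 °C with inverse addition the aldehyde reacts much faster than the methyl ester. The C6 carbinol forms as both epimers, which is of no consequence because C6 becomes a carbonyl group in step 6.

**Step 5**
Reactants: 10 methyl (3Z)-18-[4-(benzyloxy)phenyl]-6-hydroxy-4-methyloctadec-3-enoate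
Product: 11 methyl 2-[(2S,3R)-3-{14-[4-(benzyloxy)phenyl]-2-hydroxytetradecyl}-3-methyloxiran-2-yl]acetate (both carbinol epimers)
Conditions: L-fructose-derived Shi ketone (30 mol %), Oxone, K2CO3, Bu4NHSO4 (cat.), MeCN–(MeO)2CH2–aq. Na2B4O7/EDTA buffer, 0 °C
Reagents that add atoms: potassium peroxymonosulfate (active part of Oxone), [K+].[O-]S(=O)(=O)OO
Why: Shi asymmetric epoxidation (chiral dioxirane, spiro transition state): the only vinylic hydrogen, on C3, takes the hindered quadrant next to the fused ketal of the catalyst, and with this catalyst enantiomer oxygen should reach the face that makes C3 (S) and C4 (R). The transfer is suprafacial, so the Z-alkene gives the cis-epoxide and both centres are set in one event. It is run before the ketone exists because a β,γ-unsaturated or β,γ-epoxy ketone would not stand the basic medium.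

**Step 6**
Reactants: 11 methyl 2-[(2S,3R)-3-{14-[4-(benzyloxy)phenyl]-2-hydroxytetradecyl}-3-methyloxiran-2-yl]acetate
Product: 12 methyl 2-[(2S,3R)-3-{14-[4-(benzyloxy)phenyl]-2-oxotetradecyl}-3-methyloxiran-2-yl]acetate
Conditions: Dess–Martin periodinane, pyridine, CH2Cl2, 0 °C
Reagents that add atoms: none
Why: Dess–Martin oxidation under pyridine buffer is neutral enough for the trisubstituted epoxide and avoids base-induced opening of the β,γ-epoxy ketone; both carbinol epimers converge on one compound.

**Step 7**
Reactants: 12 methyl 2-[(2S,3R)-3-{14-[4-(benzyloxy)phenyl]-2-oxotetradecyl}-3-methyloxiran-2-yl]acetate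
Product: 14 (3aS,6aS)-5-{12-[4-(benzyloxy)phenyl]dodecyl}-5-methoxy-6a-methyltetrahydrofuro[3,2-b]furan-2(3H)-one (both C6 anomers), via (3aS,6aS)-5-{12-[4-(benzyloxy)phenyl]dodecyl}-5-hydroxy-6a-methyltetrahydrofuro[3,2-b]furan-2(3H)-one 13 (not isolated)
Conditions: CSA (cat.), CH2Cl2, H2O (2 equiv), 0 °C to rt; then MeOH, 3 Å MS, rt
Reagents that add atoms: water, O; methanol, CO
Why: Acid-catalysed epoxide-opening lactonisation followed by ketalisation: the ester carbonyl oxygen attacks the activated epoxide at its tertiary carbon C4 from the rear (inversion, 4R to 4S, five-membered ring) and water collapses the dialkoxycarbenium ion to the lactone. The freed C3 hydroxyl, placed cis to the C5 arm by anti opening of the cis-epoxide, adds to the C6 ketone to give 13. Methanol is admitted only afterwards, so that it cannot compete for C4, and exchanges the hemiketal hydroxyl; C3 keeps its C–O bond and configuration.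

**Step 8**
Reactants: 14 (3aS,6aS)-5-{12-[4-(benzyloxy)phenyl]dodecyl}-5-methoxy-6a-methyltetrahydrofuro[3,2-b]furan-2(3H)-one
Product: 16 (3aS,5S,6aS)-5-{12-[4-(benzyloxy)phenyl]dodecyl}-5,6a-dimethyltetrahydrofuro[3,2-b]furan-2(3H)-one, via bicyclic C6 oxocarbenium methoxytrimethylaluminate 15 (not isolated)
Conditions: AlMe3 (4 equiv), CH2Cl2, −78 to −20 °C; then H2O
Reagents that add atoms: trimethylaluminium, C[Al](C)C
Why: AlMe3 binds and ionises the ketal methoxy group (SN1-type substitution at a cyclic ketal carbon, the reaction type of Lewis-acid-mediated C-glycosidation of ketosides with organoaluminium reagents), so both anomers of 14 converge on the single ion 15, to which the aluminate then passes a methyl group. No ring is closed; the step forms the C6–CH3 bond and with it the last and hardest stereocentre. In 15 the atoms C5, C6, O1, C3 and C7 are coplanar, so the ring can pucker only at C4, which leaves two envelopes. The envelope with C4 displaced towards the lactone face places the C4–O(lactone) bond pseudoaxial, where its dipole stabilises the cationic carbon, and the C4 methyl group pseudoequatorial, so both C4 substituents favour the same conformer. Attack from inside this envelope, on the face syn to the lactone oxygen and anti to the C4 methyl group, leads directly to a staggered product, whereas the other face requires either an eclipsed transition state or the envelope in which the incoming group meets a pseudoaxial C4 methyl group in a 1,3-syn contact. This face is the concave one of the bicycle, but the atom across from C6 is the sp2 lactone carbon C1, which has no endo substituent, and methyl is the smallest carbon nucleophile. The methyl group should therefore end cis to the lactone oxygen and the chain on the convex face beside C3–H and C4–CH3, which is the (6S) configuration. Chemoselectivity rests on the low temperature, at which the lactone, the aryl benzyl ether and the tertiary C4–O bond are not attacked, and on fast capture, which keeps proton loss from C5 or C7 in check.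

**Step 9**
Reactants: 16 (3aS,5S,6aS)-5-{12-[4-(benzyloxy)phenyl]dodecyl}-5,6a-dimethyltetrahydrofuro[3,2-b]furan-2(3H)-one
Product: 17 plakortone N, (3aS,5S,6aS)-5-[12-(4-hydroxyphenyl)dodecyl]-5,6a-dimethyltetrahydrofuro[3,2-b]furan-2(3H)-one
Conditions: H2 (1 atm), Pd/C, EtOAc, rt
Reagents that add atoms: none
Why: Hydrogenolysis of the aryl benzyl ether; the lactone, the dialkyl ether and the three stereocentres, none of them benzylic or allylic, are inert.

## Compound list

1 | 4-methylanisole | COc1ccc(C)cc1 | starting material
2 | 1-methoxy-4-methylcyclohexa-1,4-diene | COC1=CCC(C)=CC1 | intermediate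
3 | methyl (3Z)-6-hydroperoxy-6-methoxy-4-methylhex-3-enoate | COC(=O)C/C=C(C)\CC(OC)OO | intermediate
4 | methyl (3Z)-4-methyl-6-oxohex-3-enoate | COC(=O)C/C=C(C)\CC=O | intermediate
5 | 1-(benzyloxy)-4-bromobenzene | Brc1ccc(OCc2ccccc2)cc1 | starting material
6 | 1,12-dibromododecane | BrCCCCCCCCCCCCBr | starting material
7 | 4-(benzyloxy)phenylmagnesium bromide | Br[Mg]c1ccc(OCc2ccccc2)cc1 | intermediate
8 | 1-(benzyloxy)-4-(12-bromododecyl)benzene | BrCCCCCCCCCCCCc1ccc(OCc2ccccc2)cc1 | intermediate
9 | 12-[4-(benzyloxy)phenyl]dodecylmagnesium bromide | Br[Mg]CCCCCCCCCCCCc1ccc(OCc2ccccc2)cc1 | intermediate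
10 | methyl (3Z)-18-[4-(benzyloxy)phenyl]-6-hydroxy-4-methyloctadec-3-enoate (C6 epimers) | COC(=O)C/C=C(C)\CC(O)CCCCCCCCCCCCc1ccc(OCc2ccccc2)cc1 | intermediate
11 | methyl 2-[(2S,3R)-3-{14-[4-(benzyloxy)phenyl]-2-hydroxytetradecyl}-3-methyloxiran-2-yl]acetate (carbinol epimers) | COC(=O)C[C@@H]1O[C@]1(C)CC(O)CCCCCCCCCCCCc2ccc(OCc3ccccc3)cc2 | intermediate
12 | methyl 2-[(2S,3R)-3-{14-[4-(benzyloxy)phenyl]-2-oxotetradecyl}-3-methyloxiran-2-yl]acetate | COC(=O)C[C@@H]1O[C@]1(C)CC(=O)CCCCCCCCCCCCc2ccc(OCc3ccccc3)cc2 | intermediate
13 | (3aS,6aS)-5-{12-[4-(benzyloxy)phenyl]dodecyl}-5-hydroxy-6a-methyltetrahydrofuro[3,2-b]furan-2(3H)-one (anomers) | OC1(CCCCCCCCCCCCc3ccc(OCc4ccccc4)cc3)C[C@]2(C)OC(=O)C[C@@H]2O1 | intermediate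
14 | (3aS,6aS)-5-{12-[4-(benzyloxy)phenyl]dodecyl}-5-methoxy-6a-methyltetrahydrofuro[3,2-b]furan-2(3H)-one (anomers) | COC1(CCCCCCCCCCCCc3ccc(OCc4ccccc4)cc3)C[C@]2(C)OC(=O)C[C@@H]2O1 | intermediate
15 | bicyclic C6 oxocarbenium ion (C6=O1+, 3S,4S) with methoxytrimethylaluminate counter-ion | O=C1C[C@@H]2[O+]=C(CCCCCCCCCCCCc3ccc(OCc4ccccc4)cc3)C[C@]2(C)O1.C[Al-](C)(C)OC | intermediate
16 | (3aS,5S,6aS)-5-{12-[4-(benzyloxy)phenyl]dodecyl}-5,6a-dimethyltetrahydrofuro[3,2-b]furan-2(3H)-one | C[C@]1(CCCCCCCCCCCCc3ccc(OCc4ccccc4)cc3)C[C@]2(C)OC(=O)C[C@@H]2O1 | intermediate
17 | plakortone N | C[C@]1(CCCCCCCCCCCCc2ccc(O)cc2)C[C@]2(C)OC(=O)C[C@@H]2O1 | target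

## Step count and least certain steps

Total step count: 9. Longest linear sequence: 8 (steps 1, 2, 4, 5, 6, 7, 8, 9 from compound 1).

**Step 8 (key step).**
- Most likely failure: weak or inverted facial selectivity in the methyl transfer. AlMe3 is a very reactive nucleophile with an early transition state, and the aluminate may hand over its methyl group within the contact ion pair on the side from which methoxide left.
- Second failure mode: proton loss from C5 or C7 of 15 instead of capture, which opens the way to expulsion of the C4 carboxylate and aromatisation.

**Step 5.**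
- Most likely failure: insufficient enantiofacial discrimination, because the alkene carries three unbranched alkyl groups of similar size and a planar transition state can compete with the spiro one.
- Second failure mode: base-induced opening of the β,γ-epoxy ester at the pH of the reaction.
- Fallback: hydroxyl-directed metal catalysis on the small fragment, with the chain joined after the epoxidation. It sets out from 4 and comes back at 11. NaBH4 reduces 4 to methyl (3Z)-6-hydroxy-4-methylhex-3-enoate F1. Directed catalytic asymmetric epoxidation of this primary homoallylic alcohol uses a Zr(IV) or Hf(IV) alkoxide, a chiral bishydroxamic acid ligand and cumene hydroperoxide, and both ligand enantiomers are accessible. It gives methyl 2-[(2S,3R)-3-(2-hydroxyethyl)-3-methyloxiran-2-yl]acetate F2. Dess–Martin oxidation gives methyl 2-[(2S,3R)-3-methyl-3-(2-oxoethyl)oxiran-2-yl]acetate F3, and addition of 9 at −78 °C gives 11.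

**Step 7.**
- Most likely failure: loss of stereochemical integrity at C4 through an SN1-like opening.
- Further failure modes: competing opening at C3 by the ketone oxygen, which would lead into the enantiomeric series and erode enantiopurity; and acid-induced loss of water or methanol across C5–C6 followed by expulsion of the carboxylate and aromatisation.
- Fallback: the two ring closures are taken apart, so that the lactone is made while no C6 carbonyl exists and no oxocarbenium chemistry is possible. It sets out from 11 and comes back at 13. CSA in wet CH2Cl2 converts 11 into (4S,5S)-5-{14-[4-(benzyloxy)phenyl]-2-hydroxytetradecyl}-4-hydroxy-5-methyldihydrofuran-2(3H)-one F4. Chemoselective oxidation with a hindered nitroxyl catalyst (TEMPO, PhI(OAc)2) should take the unhindered C6 carbinol in preference to the neopentyl-type, inductively deactivated C3 carbinol. The keto alcohol closes at once to 13, which is ketalised with PPTS in MeOH to 14.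

**Step 4.**
- Most likely failure: deprotonation of the doubly activated C5–H (α to the aldehyde and allylic) by the basic Grignard reagent, with enolisation and migration of the double bond into conjugation.
- Second failure mode: competing attack on the ester.
- Fallback: the C6–C7 bond is made on the arene before dearomatisation, so that ozonolysis reveals the ketone directly and no carbonyl addition or alcohol oxidation is needed. It sets out from 8 and comes back at 12. Purchased 2-bromo-4-methylanisole is converted into (2-methoxy-5-methylphenyl)magnesium bromide F5 and coupled with 8 under the conditions of step 3. This gives 2-{12-[4-(benzyloxy)phenyl]dodecyl}-1-methoxy-4-methylbenzene F6. Birch reduction cleaves the benzyl ether first, and the resulting phenoxide ring resists reduction while the anisole ring is reduced, giving 4-[12-(2-methoxy-5-methylcyclohexa-1,4-dien-1-yl)dodecyl]phenol F7. Benzylation (BnBr, K2CO3) gives 1-(benzyloxy)-4-[12-(2-methoxy-5-methylcyclohexa-1,4-dien-1-yl)dodecyl]benzene F8. Selective ozonolysis of the tetrasubstituted enol ether bond gives methyl (3Z)-18-[4-(benzyloxy)phenyl]-4-methyl-6-oxooctadec-3-enoate F9. Shi epoxidation in its near-neutral variant gives 12.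

## Further compounds

F1 | step 5 | methyl (3Z)-6-hydroxy-4-methylhex-3-enoate | COC(=O)C/C=C(C)\CCO
F2 | step 5 | methyl 2-[(2S,3R)-3-(2-hydroxyethyl)-3-methyloxiran-2-yl]acetate | COC(=O)C[C@@H]1O[C@]1(C)CCO
F3 | step 5 | methyl 2-[(2S,3R)-3-methyl-3-(2-oxoethyl)oxiran-2-yl]acetate | COC(=O)C[C@@H]1O[C@]1(C)CC=O
F4 | step 7 | (4S,5S)-5-{14-[4-(benzyloxy)phenyl]-2-hydroxytetradecyl}-4-hydroxy-5-methyldihydrofuran-2(3H)-one | OC(CCCCCCCCCCCCc3ccc(OCc4ccccc4)cc3)C[C@]1(C)OC(=O)C[C@@H]1O
F5 | step 4 | (2-methoxy-5-methylphenyl)magnesium bromide | COc1ccc(C)cc1[Mg]Br
F6 | step 4 | 2-{12-[4-(benzyloxy)phenyl]dodecyl}-1-methoxy-4-methylbenzene | COc1ccc(C)cc1CCCCCCCCCCCCc2ccc(OCc3ccccc3)cc2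
F7 | step 4 | 4-[12-(2-methoxy-5-methylcyclohexa-1,4-dien-1-yl)dodecyl]phenol | COC1=C(CCCCCCCCCCCCc2ccc(O)cc2)CC(C)=CC1
F8 | step 4 | 1-(benzyloxy)-4-[12-(2-methoxy-5-methylcyclohexa-1,4-dien-1-yl)dodecyl]benzene | COC1=C(CCCCCCCCCCCCc2ccc(OCc3ccccc3)cc2)CC(C)=CC1
F9 | step 4 | methyl (3Z)-18-[4-(benzyloxy)phenyl]-4-methyl-6-oxooctadec-3-enoate | COC(=O)C/C=C(C)\CC(=O)CCCCCCCCCCCCc1ccc(OCc2ccccc2)cc1
A1 | alternative 1 | (5S)-5-[(2S)-2-hydroxy-14-(4-hydroxyphenyl)-2-methyltetradecyl]-5-methylfuran-2(5H)-one | C[C@](O)(CCCCCCCCCCCCc2ccc(O)cc2)C[C@]1(C)OC(=O)C=C1
A2 | alternative 2 | (3S,5S)-17-(4-hydroxyphenyl)-3,5-dimethylheptadec-1-ene-3,5-diol | C[C@](O)(CCCCCCCCCCCCc1ccc(O)cc1)C[C@](C=C)(C)O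
A3 | alternative 3 | (2S)-2-{12-[4-(benzyloxy)phenyl]dodecyl}-2,4-dimethyl-2,3-dihydrofuran | C[C@]1(CCCCCCCCCCCCc2ccc(OCc3ccccc3)cc2)CC(C)=CO1
A4 | alternative 3 | cis-fused 3-{12-[4-(benzyloxy)phenyl]dodecyl}-3,5-dimethyl-2-oxabicyclo[3.2.0]heptan-6-one with the target configuration at C3, C4 and C6 | C[C@]1(CCCCCCCCCCCCc3ccc(OCc4ccccc4)cc3)C[C@]2(C)C(=O)C[C@@H]2O1
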